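**The neighbour.** Delta, the simulated run nearest to Wednesday's flask, was charged with 0.0100 M more X. At 15.0 h its L lay near 14.6%, with E at 0% and J at 7.5%. These add up to 22.1%, so I took most of the missing J as an unseen mono adduct, holding one X where L holds three.

| setting | delta | alpha | eta | Wednesday's | Sunday's | Monday's |
|---|---|---|---|---|---|---|
| J | 0.20 M | 0.20 M | 0.20 M | 0.20 M | 0.20 M | 0.20 M |
| X | 0.25 M | 0.32 M | 0.51 M | 0.240 M | 0.400 M | 0.500 M |
| remark | run made earlier | run made earlier | run made earlier |  |  |  |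
| time |  |  |  | 20 h | 20 h | 20 h |

| run | time / h | L / % | E / % | J / % |
|---|---|---|---|---|
| delta | 1.00 | 6.8 | 1.8 | 13.2 |
| delta | 2.50 | 11.1 | 1.2 | 10.4 |
| delta | 6.00 | 13.7 | 0.1 | 9.8 |
| delta | 15.0 | 14.6 | 0 | 7.5 |
| alpha | 2.00 | 16.2 | 2.0 | 3.2 |
| alpha | 5.00 | 23.9 | 1.1 | 2.9 |
| alpha | 10.0 | 28.2 | 0 | 1.7 |
| alpha | 15.0 | 28.7 | 0 | 1.8 |
| eta | 4.00 | 36.1 | 7.7 | 0.4 |
| eta | 8.00 | 49.5 | 3.7 | 0 |
| eta | 10.0 | 54.3 | 4.6 | 0 |
| eta | 15.0 | 61.1 | 2.5 | 0.1 |

(standard deviation of a reading: 0.5 percentage points)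



1. amount of L at the end, in percent of the J charged, for each flask in turn (Wednesday's, Sunday's, Monday's)

**The ceiling.** I worked from what was left. I took X charged per J, subtracted one, added the fraction of J left, and divided by two. This L ceiling was 16.2% for delta, and delta's L reading stood at 0.898 of it.

**Wednesday's reckoning.** From delta to alpha the J reading fell with more X, so I carried the same factor per molar of X back to Wednesday's flask. That gave about 9.20% of J left. Wednesday's ceiling came to 14.6%, lower than delta's, and delta's ratio put L near 13.1%. With J left taken as nil, I put Sunday's ceiling at 50.0% and Monday's at 75.0%. I expected L to end under its own ceiling in each of these flasks.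

**The result.** The forecast gave 13%, 46% and 65%, noting that “the eta run is still climbing”. The simulation gave 13.1%, 47.2% and 64.4%.

    X + Z → L (k = 0.0196 M⁻¹ s⁻¹)
    J + X → Q (k = 0.00787 M⁻¹ s⁻¹)
    X + Q → Z (k = 0.00108 M⁻¹ s⁻¹)
    E ⇌ G (K = 2.21, k = 5.11 × 10⁻⁴ s⁻¹)
    X + L ⇌ E (K = 12.0 M⁻¹, k = 0.0201 M⁻¹ s⁻¹)

**The way back.** Wednesday's X, the limiting reagent, ended at 0% of its charge, and L reached 0.870 of the ceiling reckoned with the J left there; delta's L reading had stood at 0.898 of its ceiling of 16.2%. Sunday's L reached 0.942 of its ceiling of 50.1%, although X + L runs on to E and E to G. In Sunday's flask the back reactions of E and of G returned that material to L. Without the step from G to E, Sunday's L ended at 17.2%, and without the step from E to X + L, at 3.58%.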